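**Strategy.** Everything rests on opening ring C, the γ-lactone, at O–C7 and C17–C8, which exposes the 1,2-dielectrophile hidden in the C7(O)–C8(OH) unit of the ten-membered ring B: a C7 bromide next to a C8 ketone. In one pot a 2-bromopropanoate displaces that bromide through oxygen and zinc then converts its own C–Br bond into a Reformatsky enolate that adds to C8, closing the β-hydroxy lactone and setting C7, C8 and C17. The bromo ketone arises from an anionic oxy-Cope ring expansion of a quinone Diels–Alder-derived trans-decalin bearing an axial C8 vinyl and an equatorial C3 allenyl group, which delivers the 3Z,5(16)-diene, the C8 ketone and its C7 enolate at once.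

Key step: step 14

Numbering and descriptors: briarane numbering is used. Ring A = C1, C10, C11, C12, C13, C14 (C15 = methyl on C1, C20 = methyl on C11). Ring B = the ten-membered ring C1 to C10 (C16 = exocyclic methylene on C5). Ring C = the lactone C7, C8, C17, C19, O (C18 = methyl on C17). Ring D = the temporary six-membered ring C1, C2, C3, C8, C9, C10 of the decalin stage, whose C3–C8 bond is cleaved in step 13. β is the face of the C15 methyl, α the opposite face.

Assumption: the (S)-configured oxazaborolidinium ion is taken to shield the quinone face that leads to the (1R) adduct; if its facial sense is the opposite, the equally accessible (R)-catalyst is used and nothing else changes.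

Assumption: 2-methoxy-5-methyl-1,4-benzoquinone (3) is treated as a purchasable compound.

Step 1
Reactants: 1 pent-1-en-3-one
Product: 2 (Z)-3-(triisopropylsilyloxy)penta-1,3-diene
Conditions: iPr3SiOTf, Et3N, CH2Cl2, 0 °C
Reagents that add atoms: triisopropylsilyl triflate, CC(C)[Si](C(C)C)(C(C)C)OS(=O)(=O)C(F)(F)F
Why: Soft enolization and O-silylation of the ethyl ketone (silyl dienol ether formation) gives the 2-silyloxy diene, the Z enol ether following from the usual preference of amine/silyl triflate enolization of ethyl ketones.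

Step 2
Reactants: 3 2-methoxy-5-methyl-1,4-benzoquinone; 4 prop-2-yn-1-ol
Product: 5 2-methyl-5-(prop-2-yn-1-yloxy)-1,4-benzoquinone
Conditions: TsOH·H2O (5 mol%), toluene, 60 °C, 4 Å molecular sieves
Reagents that add atoms: none
Why: Acid-catalysed alkoxy exchange (addition–elimination at the vinylogous ester carbon of the quinone) replaces methoxy by propargyloxy and is driven by removal of methanol; no stereocentre is formed.

Step 3
Reactants: 5 2-methyl-5-(prop-2-yn-1-yloxy)-1,4-benzoquinone; 2 (Z)-3-(triisopropylsilyloxy)penta-1,3-diene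
Product: 7 trans-fused enedione (1β-methyl; H10 α; 11α-methyl; ring D 8-propargyloxy-3-ene-2,9-dione; ring A 12-silyloxy-12-ene), via cis-fused cycloadduct 6 (not isolated)
Conditions: (S)-o-tolyl-oxazaborolidine (from (S)-α,α-diphenylprolinol) activated by Tf2NH (20 mol%), CH2Cl2, −78 °C; then DBU (0.2 equiv), 0 °C
Reagents that add atoms: none
Why: Catalytic enantioselective quinone Diels–Alder reaction in which the boron cation binds the more basic vinylogous-ester carbonyl (C2), so that the nucleophilic diene terminus C11 bonds to C10 and the diene adds endo to the methyl-bearing double bond, setting C1 and C11 (methyl α), after which DBU should epimerise C10 to the trans ring fusion.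

Step 4
Reactants: 7 trans-fused enedione
Product: 8 2β,9β-diol (ring D 8-propargyloxy-3-ene retained)
Conditions: LiAlH4, THF, −78 to 0 °C; aqueous NaOH work-up
Reagents that add atoms: none
Why: Hydride 1,2-reduction of both ring D carbonyls from the α-face, anti to the angular C15 methyl, sets C2 (equatorial β-OH) and C9 (axial β-OH); both enol ethers are inert and no acid is used, so no allylic transposition is triggered.

Step 5
Reactants: 8 2β,9β-diol
Product: 9 2β,9β-bis(4-methoxybenzyl) ether
Conditions: NaH, 4-methoxybenzyl chloride, Bu4NI (cat.), DMF, 0 °C to rt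
Reagents that add atoms: 4-methoxybenzyl chloride, COc1ccc(CCl)cc1
Why: Williamson etherification of both secondary alkoxides; the enol ethers and the terminal alkyne tolerate NaH at this temperature and no stereocentre is touched.

Step 6
Reactants: 9 2β,9β-bis(4-methoxybenzyl) ether
Product: 10 ring A 13-en-12-one (11α-methyl)
Conditions: 2-iodoxybenzoic acid (IBX), 4-methoxypyridine N-oxide, DMSO, rt
Reagents that add atoms: none
Why: Dehydrogenation of a silyl enol ether by IBX·4-methoxypyridine N-oxide (silicon-to-iodine exchange at the enol oxygen, then loss of the C14 hydrogen) gives the enone regiospecifically; the alkyl enol ether of ring D has no O–Si bond to exchange and the PMB ethers are stable at room temperature.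

Step 7
Reactants: 10 ring A 13-en-12-one (11α-methyl)
Product: 12 ring A 13-en-12-one with 11β-methyl, via dilithium dienolate acetylide 11 (not isolated)
Conditions: LiN(iPr)2 (2.3 equiv), THF, −78 °C; then 2,6-di-tert-butyl-4-methylphenol, −78 °C; aqueous NH4Cl
Reagents that add atoms: none
Why: Kinetic α′-deprotonation of the enone (the alkyne C–H consumes the second equivalent) followed by kinetic protonation of the cross-conjugated dienolate from the α-face, the face not screened by the 1,3-related axial C15 methyl, should invert C11 to the less stable β-methyl epimer.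

Step 8
Reactants: 12 ring A 13-en-12-one with 11β-methyl
Product: 13 13α,14α-epoxy-12-ketone
Conditions: 30% H2O2, NaOH (0.2 equiv), MeOH–THF, 0 °C, short reaction time
Reagents that add atoms: hydrogen peroxide, OO
Why: Weitz–Scheffer nucleophilic epoxidation in which hydroperoxide adds to C14 anti to the adjacent C15 methyl and closes the α-epoxide; brief exposure to catalytic base at 0 °C should leave the poorly aligned equatorial H11 in place.

Step 9
Reactants: 13 13α,14α-epoxy-12-ketone
Product: 14 12β,14α-diol (C13 methylene)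
Conditions: LiAlH4, THF, 0 °C to rt; aqueous NaOH work-up
Reagents that add atoms: none
Why: Hydride reduction of the ketone and trans-diaxial (Fürst–Plattner) opening of the epoxide at the less hindered C13 leave the axial 14α-hydroxyl; the C12 carbinol configuration (β expected from attack anti to the axial C20 methyl) is immaterial because C12 is oxidised later.

Step 10
Reactants: 14 12β,14α-diol
Product: 15 12β,14α-bis(tert-butyldimethylsilyl) ether
Conditions: tBuMe2SiOTf (3 equiv), 2,6-lutidine, CH2Cl2, −20 °C to rt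
Reagents that add atoms: tert-butyldimethylsilyl triflate, CC(C)(C)[Si](C)(C)OS(=O)(=O)C(F)(F)F
Why: Silyl triflate silylation of both secondary alcohols (needed for the hindered axial C14 hydroxyl) under buffered conditions that spare the enol ether.

Step 11
Reactants: 15 12β,14α-bis(tert-butyldimethylsilyl) ether
Product: 16 ring D 8-ketone with 3α-(propa-1,2-dienyl) group (equatorial)
Conditions: o-xylene, 140 °C, 2,6-di-tert-butyl-4-methylphenol (cat.), base-washed glassware
Reagents that add atoms: none
Why: Thermal propargyl Claisen ([3,3]-sigmatropic, Saucy–Marbet) rearrangement of the propargyl enol ether unveils the C8 ketone and forms the C3–C4 bond with the allene; C4 is delivered to the α-face of C3, anti to the C15 methyl, and the equatorial 3α isomer is in any case the thermodynamic one at this epimerisable centre.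

Step 12
Reactants: 16 ring D 8-ketone with 3α-(propa-1,2-dienyl) group; 17 vinylmagnesium bromide
Product: 18 tertiary carbinol (8β-hydroxyl equatorial; 8α-vinyl axial)
Conditions: CeCl3 (anhydrous), THF, −78 °C; aqueous NH4Cl
Reagents that add atoms: none
Why: Organocerium 1,2-addition (non-basic, so the α-allenyl ketone is not enolised) in which the nucleophile attacks axially from the α-face, anti to the axial C9–OPMB bond (polar Felkin–Anh), setting C8 with equatorial hydroxyl and axial vinyl.

Step 13
Reactants: 18 tertiary carbinol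
Product: 20 ring B (7R)-7-bromo-8-ketone with 3Z,5(16)-diene, via potassium enolate 19 (not isolated)
Conditions: KN(SiMe3)2, 18-crown-6, THF, −78 to 0 °C; then N-bromosuccinimide, −78 °C; aqueous NH4Cl
Reagents that add atoms: N-bromosuccinimide, O=C1CCC(=O)N1Br
Why: Anionic oxy-Cope ring expansion through the chair transition state of the cis-related axial vinyl and equatorial allenyl groups, in which C2 is axial so that C3=C4 forms Z and the allene central carbon C5 bonds to C6 while keeping the C5=C16 methylene; the ring-trans enolate is then brominated (enolate α-halogenation) on its outer β-face, which should set C7 as R.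

Step 14
Reactants: 20 ring B (7R)-7-bromo-8-ketone; 21 2-bromopropanoic acid (racemic)
Product: 24 β-hydroxy-γ-lactone (ring C closed; C6 methylene; PMB and silyl ethers retained), via bromopropanoate ester 22 (not isolated), via zinc enolate 23 (not isolated)
Conditions: Cs2CO3, DMF, 0 °C to rt; then Zn dust (Me3SiCl-activated), THF, 45 °C; aqueous NH4Cl
Reagents that add atoms: none
Why: The cesium carboxylate of 21 displaces the α-keto bromide at C7 by SN2 with inversion (O–C7 bond), and zinc then inserts into the remaining C–Br bond to give a Reformatsky enolate whose carbon C17 adds to the C8 ketone (C17–C8 bond). The closest known chemistry is O-alkylation of carboxylates by α-halo ketones followed by the intramolecular Reformatsky reaction of an α-(α-bromoacyloxy) ketone, the classical entry to β-hydroxy-γ-lactones and butenolides. Ring C is closed by a 5-exo-trig attack of the enolate carbon on the carbonyl (5-(enolendo)-exo-trig, which a carbon-bound zinc enolate tolerates). C7 is set by inversion of the (7R)-bromide; C8 is set because the tether on the α-face can deliver C17 only to the α-face of the carbonyl, which is also the face anti to the C9–OPMB bond, giving the cis-fused lactone with the hydroxyl cis to H7; C17 is set by placing its methyl away from C9 in the zinc-chelated aldolate and remains correctable by base equilibration. The step needs substitution to outrun dehydrobromination and enolate formation only at the propanoate: the first is secured by α-carbonyl activation of C7 toward a weakly basic nucleophile, the second by generating the enolate reductively at the only C–Br bond, so that the ketone α-hydrogens at C7 and C9 are never removed.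

Step 15
Reactants: 24 β-hydroxy-γ-lactone
Product: 25 (6R)-6-hydroxy derivative (allylic alcohol; C6 epimeric to the chloride of 31)
Conditions: SeO2 (0.3 equiv), tBuOOH, CH2Cl2, rt
Reagents that add atoms: tert-butyl hydroperoxide, CC(C)(C)OO
Why: SeO2 allylic hydroxylation (ene reaction, then [2,3]-sigmatropic shift) at C6, the only allylic methylene of the 1,1-disubstituted C5=C16 alkene, with oxygen expected on the β-face of ring B, opposite the α-fused lactone.

Step 16
Reactants: 25 (6R)-6-hydroxy derivative
Product: 26 (6S)-6-chloride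
Conditions: PPh3, hexachloroacetone, CH2Cl2, −20 °C
Reagents that add atoms: hexachloroacetone, ClC(Cl)(Cl)C(=O)C(Cl)(Cl)Cl
Why: Appel-type chlorination converts the secondary allylic alcohol into the chloride by SN2 with inversion under conditions known to minimise allylic transposition; the hindered tertiary C8 hydroxyl should not react.

Step 17
Reactants: 26 (6S)-6-chloride
Product: 27 2β,9β-diol
Conditions: DDQ, CH2Cl2–pH 7 buffer, 0 °C
Reagents that add atoms: none
Why: Oxidative cleavage of both PMB ethers by DDQ (benzylic hydride abstraction, then hydrolysis of the oxocarbenium ion in the wet buffered medium) leaves silyl ethers, lactone, diene and allylic chloride untouched.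

Step 18
Reactants: 27 2β,9β-diol
Product: 28 2,9-diacetate
Conditions: Ac2O, pyridine, DMAP (cat.), CH2Cl2, 0 °C to rt
Reagents that add atoms: acetic anhydride, CC(=O)OC(C)=O
Why: Acetylation of the two secondary alcohols; the tertiary C8 hydroxyl is too hindered to be acylated under these conditions.

Step 19
Reactants: 28 2,9-diacetate
Product: 29 12β,14α-diol
Conditions: HF·pyridine, THF–pyridine, 0 °C to rt
Reagents that add atoms: none
Why: Fluoride-mediated cleavage of both silyl ethers under buffered conditions that spare acetates, lactone and allylic chloride.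

Step 20
Reactants: 29 12β,14α-diol
Product: 30 12-ketone with free 14α-hydroxyl
Conditions: TEMPO (0.2 equiv), PhI(OAc)2, CH2Cl2, rt
Reagents that add atoms: none
Why: Oxoammonium (TEMPO/PhI(OAc)2) oxidation is highly sensitive to steric hindrance, so the C12 carbinol should be oxidised while the neopentyl axial C14 hydroxyl next to quaternary C1 is left; the near-neutral medium preserves the epimerisable C11 centre.

Step 21
Reactants: 30 12-ketone with free 14α-hydroxyl
Product: 31 CNP0283653.1 (target)
Conditions: butanoic anhydride, DMAP, pyridine, CH2Cl2, 0 °C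
Reagents that add atoms: butanoic anhydride, CCCC(=O)OC(=O)CCC
Why: DMAP-catalysed acylation of the remaining secondary alcohol at low temperature, mild enough to avoid β-elimination of the new acyloxy group and epimerisation at C11.

**Compound list**

1 | pent-1-en-3-one | CCC(=O)C=C | starting material
2 | (Z)-3-(triisopropylsilyloxy)penta-1,3-diene | C/C=C(\O[Si](C(C)C)(C(C)C)C(C)C)C=C | intermediate
3 | 2-methoxy-5-methyl-1,4-benzoquinone | COC1=CC(=O)C(C)=CC1=O | starting material
4 | prop-2-yn-1-ol | C#CCO | starting material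
5 | 2-methyl-5-(prop-2-yn-1-yloxy)-1,4-benzoquinone | C#CCOC1=CC(=O)C(C)=CC1=O | intermediate
6 | cis-fused cycloadduct (1β-methyl, H10 β, 11α-methyl; ring D 8-propargyloxy-3-ene-2,9-dione; ring A 12-triisopropylsilyloxy-12-ene) | C[C@@]12C(=O)C=C(OCC#C)C(=O)[C@@H]1[C@H](C)C(O[Si](C(C)C)(C(C)C)C(C)C)=CC2 | intermediate
7 | trans-fused enedione (C10 epimer of 6, H10 α) | C[C@@]12C(=O)C=C(OCC#C)C(=O)[C@H]1[C@H](C)C(O[Si](C(C)C)(C(C)C)C(C)C)=CC2 | intermediate
8 | 2β,9β-diol of 7 | C[C@@]12[C@@H](O)C=C(OCC#C)[C@@H](O)[C@H]1[C@H](C)C(O[Si](C(C)C)(C(C)C)C(C)C)=CC2 | intermediate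
9 | 2β,9β-bis(4-methoxybenzyl) ether of 8 | C[C@@]12[C@@H](OCc3ccc(OC)cc3)C=C(OCC#C)[C@@H](OCc3ccc(OC)cc3)[C@H]1[C@H](C)C(O[Si](C(C)C)(C(C)C)C(C)C)=CC2 | intermediate
10 | ring A 13-en-12-one, 11α-methyl | C[C@@]12[C@@H](OCc3ccc(OC)cc3)C=C(OCC#C)[C@@H](OCc3ccc(OC)cc3)[C@H]1[C@H](C)C(=O)C=C2 | intermediate
11 | dilithium dienolate acetylide of 10 (C11=C12–O−, C13=C14, lithium alkynide) | [Li+].[Li+].C[C@@]12[C@@H](OCc3ccc(OC)cc3)C=C(OCC#[C-])[C@@H](OCc3ccc(OC)cc3)[C@H]1C(C)=C([O-])C=C2 | intermediate
12 | ring A 13-en-12-one, 11β-methyl (C11 epimer of 10) | C[C@@]12[C@@H](OCc3ccc(OC)cc3)C=C(OCC#C)[C@@H](OCc3ccc(OC)cc3)[C@H]1[C@@H](C)C(=O)C=C2 | intermediate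
13 | 13α,14α-epoxy-12-ketone | C[C@@]12[C@@H](OCc3ccc(OC)cc3)C=C(OCC#C)[C@@H](OCc3ccc(OC)cc3)[C@H]1[C@@H](C)C(=O)[C@@H]3O[C@H]23 | intermediate
14 | 12β,14α-diol | C[C@@]12[C@@H](OCc3ccc(OC)cc3)C=C(OCC#C)[C@@H](OCc3ccc(OC)cc3)[C@H]1[C@@H](C)[C@@H](O)C[C@@H]2O | intermediate
15 | 12β,14α-bis(tert-butyldimethylsilyl) ether | C[C@@]12[C@@H](OCc3ccc(OC)cc3)C=C(OCC#C)[C@@H](OCc3ccc(OC)cc3)[C@H]1[C@@H](C)[C@@H](O[Si](C)(C)C(C)(C)C)C[C@@H]2O[Si](C)(C)C(C)(C)C | intermediate
16 | ring D 8-ketone with equatorial 3α-(propa-1,2-dienyl) group | C[C@@]12[C@@H](OCc3ccc(OC)cc3)[C@H](C=C=C)C(=O)[C@@H](OCc3ccc(OC)cc3)[C@H]1[C@@H](C)[C@@H](O[Si](C)(C)C(C)(C)C)C[C@@H]2O[Si](C)(C)C(C)(C)C | intermediate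
17 | vinylmagnesium bromide | C=C[Mg]Br | starting material
18 | tertiary carbinol (8β-OH equatorial, 8α-vinyl axial, 3α-allenyl) | C[C@@]12[C@@H](OCc3ccc(OC)cc3)[C@H](C=C=C)[C@](O)(C=C)[C@@H](OCc3ccc(OC)cc3)[C@H]1[C@@H](C)[C@@H](O[Si](C)(C)C(C)(C)C)C[C@@H]2O[Si](C)(C)C(C)(C)C | intermediate
19 | potassium enolate of the ring B 8-ketone (C7=C8 ring-trans, 3Z,5(16)-diene) | [K+].C=C1/C=C\[C@H](OCc3ccc(OC)cc3)[C@]2(C)[C@H]([C@@H](C)[C@@H](O[Si](C)(C)C(C)(C)C)C[C@@H]2O[Si](C)(C)C(C)(C)C)[C@H](OCc3ccc(OC)cc3)/C([O-])=C/C1 | intermediate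
20 | ring B (7R)-7-bromo-8-ketone, 3Z,5(16)-diene | C=C1/C=C\[C@H](OCc3ccc(OC)cc3)[C@]2(C)[C@H]([C@@H](C)[C@@H](O[Si](C)(C)C(C)(C)C)C[C@@H]2O[Si](C)(C)C(C)(C)C)[C@H](OCc3ccc(OC)cc3)C(=O)[C@H](Br)C1 | intermediate
21 | 2-bromopropanoic acid (racemic) | CC(Br)C(=O)O | starting material
22 | 7-(2-bromopropanoyloxy)-8-ketone (C7 inverted, O on the α-face) | C=C1/C=C\[C@H](OCc3ccc(OC)cc3)[C@]2(C)[C@H]([C@@H](C)[C@@H](O[Si](C)(C)C(C)(C)C)C[C@@H]2O[Si](C)(C)C(C)(C)C)[C@H](OCc3ccc(OC)cc3)C(=O)[C@@H](OC(=O)C(C)Br)C1 | intermediate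
23 | bromozinc (Reformatsky) enolate of 22 | C=C1/C=C\[C@H](OCc3ccc(OC)cc3)[C@]2(C)[C@H]([C@@H](C)[C@@H](O[Si](C)(C)C(C)(C)C)C[C@@H]2O[Si](C)(C)C(C)(C)C)[C@H](OCc3ccc(OC)cc3)C(=O)[C@@H](OC(=O)C(C)[Zn]Br)C1 | intermediate
24 | β-hydroxy-γ-lactone (ring C closed, C6 methylene) | C=C1/C=C\[C@H](OCc3ccc(OC)cc3)[C@]2(C)[C@H]([C@@H](C)[C@@H](O[Si](C)(C)C(C)(C)C)C[C@@H]2O[Si](C)(C)C(C)(C)C)[C@H](OCc3ccc(OC)cc3)[C@@]2(O)[C@H](C)C(=O)O[C@H]2C1 | intermediate
25 | (6R)-6-hydroxy lactone | C=C1/C=C\[C@H](OCc3ccc(OC)cc3)[C@]2(C)[C@H]([C@@H](C)[C@@H](O[Si](C)(C)C(C)(C)C)C[C@@H]2O[Si](C)(C)C(C)(C)C)[C@H](OCc3ccc(OC)cc3)[C@@]2(O)[C@H](C)C(=O)O[C@H]2[C@@H]1O | intermediate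
26 | (6S)-6-chloro lactone | C=C1/C=C\[C@H](OCc3ccc(OC)cc3)[C@]2(C)[C@H]([C@@H](C)[C@@H](O[Si](C)(C)C(C)(C)C)C[C@@H]2O[Si](C)(C)C(C)(C)C)[C@H](OCc3ccc(OC)cc3)[C@@]2(O)[C@H](C)C(=O)O[C@H]2[C@H]1Cl | intermediate
27 | 2,9-diol (12,14-bis-silyl ether) | C=C1/C=C\[C@H](O)[C@]2(C)[C@H]([C@@H](C)[C@@H](O[Si](C)(C)C(C)(C)C)C[C@@H]2O[Si](C)(C)C(C)(C)C)[C@H](O)[C@@]2(O)[C@H](C)C(=O)O[C@H]2[C@H]1Cl | intermediate
28 | 2,9-diacetate (12,14-bis-silyl ether) | C=C1/C=C\[C@H](OC(C)=O)[C@]2(C)[C@H]([C@@H](C)[C@@H](O[Si](C)(C)C(C)(C)C)C[C@@H]2O[Si](C)(C)C(C)(C)C)[C@H](OC(C)=O)[C@@]2(O)[C@H](C)C(=O)O[C@H]2[C@H]1Cl | intermediate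
29 | 2,9-diacetate 12β,14α-diol | C=C1/C=C\[C@H](OC(C)=O)[C@]2(C)[C@H]([C@@H](C)[C@@H](O)C[C@@H]2O)[C@H](OC(C)=O)[C@@]2(O)[C@H](C)C(=O)O[C@H]2[C@H]1Cl | intermediate
30 | 2,9-diacetate 12-ketone 14α-ol | C=C1/C=C\[C@H](OC(C)=O)[C@]2(C)[C@H]([C@@H](C)C(=O)C[C@@H]2O)[C@H](OC(C)=O)[C@@]2(O)[C@H](C)C(=O)O[C@H]2[C@H]1Cl | intermediate
31 | CNP0283653.1 | C=C1/C=C\[C@H](OC(C)=O)[C@]2(C)[C@H]([C@@H](C)C(=O)C[C@@H]2OC(=O)CCC)[C@H](OC(C)=O)[C@@]2(O)[C@H](C)C(=O)O[C@H]2[C@H]1Cl | target

**Step count.** Total: 21 steps. Longest linear sequence: 20 steps (3 to 31 through steps 2 to 21; the diene branch, step 1, joins at step 3).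

**Steps most likely to fail**

Step 13 (oxy-Cope ring expansion and bromination). The tertiary potassium alkoxide may fragment by retro-addition instead of rearranging, a boat transition state may leak to the E-configured C3=C4 alkene, and a conformationally mobile enolate may lose facial control in the bromination. The fallback replaces the charge-accelerated shift by a neutral one with an isolable product. It sets out from 18, which is silylated with N-(trimethylsilyl)imidazole to the trimethylsilyl ether F1. Thermolysis of F1 (o-dichlorobenzene, about 180 °C) should give the trimethylsilyl enol ether F2 of the ten-membered ketone by a siloxy-Cope rearrangement, whose alkene geometry can be checked before going on. Bromination of F2 with N-bromosuccinimide (THF, −78 °C) comes back to the route at 20.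

Step 14 (key step). Zinc may reductively cleave the C7–O bond of the α-acyloxy ketone, or reduce unreacted bromo ketone, faster than the Reformatsky addition closes the ring. The fallback forms the enolate by deprotonation instead of reduction. It sets out from 20, which is treated with cesium propanoate (DMF, 0 °C) to give, by the same SN2 inversion, the 7-propanoyloxy ketone F3, which is isolated. Kinetic deprotonation of the unhindered ester methylene with LiN(SiMe3)2 (THF, −78 °C) and intramolecular aldol addition to C8 should then come back to the route at 24.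

Step 16 (chlorination). Chloride may attack C16 with allylic transposition (SN2′), or the activated alcohol may ionise and lose its configuration at C6. The fallback turns the transposition into the productive pathway. It sets out from 25, which is equilibrated with Ph3SiOReO3 (cat., Et2O, 0 °C) by 1,3-transposition to the conjugated primary allylic alcohol F4 (C16 hydroxyl, C5=C6 alkene). Treatment of F4 with SOCl2 in Et2O at 0 °C should return chloride to C6 with regeneration of the C5=C16 methylene through the SNi′ pathway of the chlorosulfite, coming back to the route at 26.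

**Further compounds**

F1 | step 13 | 8-O-trimethylsilyl ether of 18 | C[C@@]12[C@@H](OCc3ccc(OC)cc3)[C@H](C=C=C)[C@](O[Si](C)(C)C)(C=C)[C@@H](OCc3ccc(OC)cc3)[C@H]1[C@@H](C)[C@@H](O[Si](C)(C)C(C)(C)C)C[C@@H]2O[Si](C)(C)C(C)(C)C
F2 | step 13 | trimethylsilyl enol ether of the ring B 8-ketone (C7=C8 ring-trans, 3Z,5(16)-diene) | C=C1/C=C\[C@H](OCc3ccc(OC)cc3)[C@]2(C)[C@H]([C@@H](C)[C@@H](O[Si](C)(C)C(C)(C)C)C[C@@H]2O[Si](C)(C)C(C)(C)C)[C@H](OCc3ccc(OC)cc3)/C(O[Si](C)(C)C)=C/C1
F3 | step 14 | 7-propanoyloxy-8-ketone (C7 inverted) | C=C1/C=C\[C@H](OCc3ccc(OC)cc3)[C@]2(C)[C@H]([C@@H](C)[C@@H](O[Si](C)(C)C(C)(C)C)C[C@@H]2O[Si](C)(C)C(C)(C)C)[C@H](OCc3ccc(OC)cc3)C(=O)[C@@H](OC(=O)CC)C1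
F4 | step 16 | primary allylic alcohol (16-hydroxy, 3Z,5-diene with C4 and C7 trans on C5=C6) | OC/C=1/C=C\[C@H](OCc3ccc(OC)cc3)[C@]2(C)[C@H]([C@@H](C)[C@@H](O[Si](C)(C)C(C)(C)C)C[C@@H]2O[Si](C)(C)C(C)(C)C)[C@H](OCc3ccc(OC)cc3)[C@@]2(O)[C@H](C)C(=O)O[C@H]2/C=1
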